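The vessel is closed, stirred and isothermal, and in it substrate and partner give product with a protic impurity present.

| setting | oak | birch | cedar | larch | south | north-east | north-west | south-east | east |
|---|---|---|---|---|---|---|---|---|---|
| substrate | 10 mM | 10 mM | 10 mM | 10 mM | 20 mM | 30 mM | 10 mM | 6.0 mM | 10 mM |
| partner | 4.2 mM | 19 mM | 96 mM | 18 mM | 5.00 mM | 18.0 mM | 18.0 mM | 80.0 mM | 18.0 mM |
| protic impurity | 3 mM | 3 mM | 3 mM | 3.6 mM | 2.00 mM | 3.00 mM | 0.800 mM | 12.0 mM | 3.00 mM |
| temperature | 35 °C | 50 °C | 35 °C | 50 °C | 50 °C | 50 °C | 50 °C | 50 °C | 50 °C |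
| remark | run made earlier | run made earlier | run made earlier | run made earlier |  |  |  |  |  |
| time |  |  |  |  | 25 h | 25 h | 25 h | 25 h | 25 h |

- oak (time / h: product / %, substrate / %): 6.00: 0.1, 22.6; 12.0: 0.7, 20.0; 20.0: 0.7, 17.8; 25.0: 0.9, 16.9
- birch (time / h: product / %, substrate / %): 1.00: 1.1, 21.0; 2.50: 2.3, 19.6; 5.00: 5.3, 18.4; 12.0: 14.6, 15.5
- cedar (time / h: product / %, substrate / %): 3.00: 1.4, 24.6; 8.00: 4.3, 20.9; 15.0: 7.6, 19.4; 25.0: 12.0, 16.5
- larch (time / h: product / %, substrate / %): 1.50: 0.8, 20.1; 4.00: 3.7, 18.1; 8.00: 8.7, 17.2; 12.0: 14.2, 15.8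

(each reading ± 0.3 percentage points)



* the flasks put in order of amount of product, in percent of the substrate charged, best first, at 25 h (south / north-east / north-west / south-east / east)
* the amount of product, in percent of the substrate charged of the flask you put first, at 25 h
* the amount of product, in percent of the substrate charged of the flask you put last, at 25 h

Birch grows nearly straight, 5.3% at 5.00 h and 14.6% at 12.0 h, so each run is reckoned as one steady share of the charge per hour. The impurity is taken to remove partner mole for mole, which leaves free partner 1.20 mM in oak and 93.0 mM in cedar, both at 35 °C. Their rates are 3.60 × 10⁻⁴ /h and 0.00480 /h. In powers of ten, free partner rose by 1.89 and the rate by 1.12, so the rate bends over.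

A rate proportional to c(free partner)/(K + c(free partner)) through both readings gives K = 17.9 mM: the half-saturation concentration, the free partner at which product forms at half its ceiling rate. It is a loose reading, since oak's 0.9% carries a scatter of 0.3 percentage points.

K is assumed to hold at 50 °C, and the share per hour is assumed independent of the charge, which the earlier runs, each at 10 mM, cannot test. Birch, with 0.0122 /h at 16.0 mM free, then reckons to a ceiling of 0.0258 /h. South-east, with 68.0 mM free, reckons to 51.0%. South, with 3.00 mM free, reckons to 9.25%, but that product spends 1.85 mM of partner, and taking off half of it gives 6.70%. North-west has 17.2 mM free and east 15.0 mM. North-east has the same free partner as east, but its charge of 30 mM spends more of it. The reckoned order is south-east, north-west, east, north-east, south.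

The forecast gave south-east > north-west > east > north-east > south, from 75% down to 5.5%, holding that “a fixed mM/h is shared over the charge”, and its top stands above the figure reckoned here. The flasks give south-east > north-west > east > north-east > south, from 50.2% down to 7.78%.

    substrate ⇌ dormant form (K = 1.10, k = 2.20 × 10⁻⁴ /s, Ea = 104 kJ/mol, ΔH = −31.0 kJ/mol)
    partner + intermediate B → product (k = 0.00450 /M/s, Ea = 54.0 kJ/mol)
    substrate ⇌ intermediate A (K = 2.60, k = 0.00170 /s, Ea = 93.0 kJ/mol, ΔH = 6.00 kJ/mol)
    intermediate B ⇌ intermediate C (K = 0.720, k = 1.30 × 10⁻⁴ /s, Ea = 92.0 kJ/mol, ΔH = −26.0 kJ/mol)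
    substrate ⇌ intermediate B (K = 0.800, k = 4.60 × 10⁻⁵ /s, Ea = 104 kJ/mol, ΔH = −35.0 kJ/mol)
    partner + protic impurity → quenched reagent (k = 0.0990 /M/s, Ea = 69.0 kJ/mol)
    (constants at 50 °C)

South-east reaches 50.2% at 25 h, against 51.0% reckoned from K. Its partner stands at 83.2% of its charge at 10 h and 81.2% at 25 h, beside 12.0 mM of quenched reagent. The same K and ceiling, put on south-east stopped at 10 h, give 20.4%, and that flask holds 23.4%.

(Readings and results stem from a simulated flask on assumed constants, and the scatter is random.)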